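**Strategy.** The 2,3-cis stereodiad of the pyran C-ring is disconnected to racemic 5,7,3′,4′-tetra-O-benzylflavan-3-one. Its C2–H lies between the C3 carbonyl, O1 and the B-ring, so C2 epimerises through the enol. A dynamic kinetic asymmetric transfer hydrogenation should therefore funnel both ketone enantiomers into the single (2R,3R)-alcohol, setting C2 and C3 together in one operation and echoing the presumed anthocyanidin-reductase pathway to epicatechin. The racemic ketone needs no stereocontrol and is built in three steps, the C4–C4a bond being closed by a gold-carbene cyclisation of an aryl propargyl ether. Acylation with O-benzyl-3,4-di-O-methylgallic acid and hydrogenolysis complete the route.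

Key step: step 4

Assumption: the target SMILES is read as the (2R,3R), 2,3-cis (epicatechin-type) flavan-3-yl 3-hydroxy-4,5-dimethoxybenzoate; compounds 1, 2, 4 and 9 are taken as catalogue chemicals.

Step 1
Reactants: 1 3,4-bis(benzyloxy)benzaldehyde; 2 ethynylmagnesium bromide
Product: 3 rac-1-[3,4-bis(benzyloxy)phenyl]prop-2-yn-1-ol
Conditions: HC≡CMgBr (0.5 M in THF, 1.3 equiv), THF, 0 °C to rt; then H2O
Reagents that add atoms: none
Why: Grignard 1,2-addition of an alkynyl nucleophile to a non-enolisable aryl aldehyde; the carbinol centre is formed racemic on purpose, since it becomes the labile C2 of ketone 7.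

Step 2
Reactants: 3 rac-1-[3,4-bis(benzyloxy)phenyl]prop-2-yn-1-ol; 4 3,5-bis(benzyloxy)phenol
Product: 5 rac-1,2-bis(benzyloxy)-4-{1-[3,5-bis(benzyloxy)phenoxy]prop-2-yn-1-yl}benzene
Conditions: PPh3, DIAD, toluene/THF, 0 °C to rt
Reagents that add atoms: none
Why: Mitsunobu etherification of a secondary propargylic alcohol with a phenol of suitable acidity (pKa about 9–10); O-alkylation at the activated carbinol carbon gives the aryl propargyl ether, and no stereocontrol is needed.

Step 3
Reactants: 5 rac-1,2-bis(benzyloxy)-4-{1-[3,5-bis(benzyloxy)phenoxy]prop-2-yn-1-yl}benzene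
Product: 7 rac-5,7-bis(benzyloxy)-2-[3,4-bis(benzyloxy)phenyl]chroman-3-one, via α-oxo gold carbene 6 (not isolated)
Conditions: Me4tBuXPhosAuNTf2 (5 mol%), 2,6-dichloropyridine N-oxide (1.5 equiv), DCE, rt, Ar
Reagents that add atoms: 2,6-dichloropyridine N-oxide, [O-][n+]1c(Cl)cccc1Cl
Why: Gold-catalysed oxidative cyclisation of an aryl propargyl ether: the N-oxide adds to the internal carbon of the gold-activated terminal alkyne, N–O cleavage gives the α-oxo gold carbene, and this is trapped in a Friedel–Crafts manner by either of the two equivalent ortho positions of the very nucleophilic phloroglucinol-type ring (six-membered closure preferred over five-membered closure onto the catechol ring), forming C4–C4a and the chroman-3-one.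

Step 4
Reactants: 7 rac-5,7-bis(benzyloxy)-2-[3,4-bis(benzyloxy)phenyl]chroman-3-one
Product: 8 (2R,3R)-5,7-bis(benzyloxy)-2-[3,4-bis(benzyloxy)phenyl]chroman-3-ol
Conditions: RuCl[(R,R)-TsDPEN](p-cymene) (2 mol%), HCO2H/Et3N (1:2), DMF, 40 °C, Ar
Reagents that add atoms: none
Why: Noyori–Ikariya asymmetric transfer hydrogenation run as a dynamic kinetic resolution: the amine reversibly removes C2–H (acidified by the C3 carbonyl, O1 and the B-ring) so that (2R)- and (2S)-7 interconvert through the achiral C2=C3 enol(ate), while the Ru–H/N–H species delivers hydride and proton to the carbonyl of the matched enantiomer in an outer-sphere six-membered transition state, and loss of CO2 from formate makes the reduction irreversible. The closest known reaction type is the dynamic kinetic (transfer) hydrogenation of racemic α-aryl and α-aryloxy cycloalkanones and 1-aryl-2-tetralone-type ketones to cis-alcohols, of which 7 is the 1-oxa analogue. No ring is closed. C3 is set by hydride delivery to the carbonyl face anti to the pseudo-equatorial C2 aryl group (the bias that makes bulky hydrides give 2,3-cis-flavan-3-ols) from the chiral Ru complex, and C2 is set by the catalyst's selection of the one rapidly equilibrating ketone enantiomer whose open face is also the catalyst's preferred face. The step needs C2 epimerisation to outrun reduction of the mismatched (2S)-ketone, which the triply activated C2–H and the amine-rich medium should secure (enolisation towards C4 is stereochemically harmless), and it needs the product to leave the equilibrium, which the absence of a carbonyl in 8 secures. The (R,R) catalyst is assigned on the model that places the arylated C2 flank in the aryl site of the standard transition state, which predicts (3R), but this assignment is uncertain; should the sense prove inverted, the (S,S) antipode of the same commercial catalyst is used with nothing else changed.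

Step 5
Reactants: 9 3-hydroxy-4,5-dimethoxybenzoic acid
Product: 10 benzyl 3-(benzyloxy)-4,5-dimethoxybenzoate
Conditions: BnBr (2.5 equiv), K2CO3 (3 equiv), DMF, 60 °C
Reagents that add atoms: benzyl bromide, BrCc1ccccc1
Why: Williamson O-benzylation of the phenoxide and O-alkylation of the carboxylate occur in one pot under standard carbonate conditions.

Step 6
Reactants: 10 benzyl 3-(benzyloxy)-4,5-dimethoxybenzoate
Product: 11 3-(benzyloxy)-4,5-dimethoxybenzoic acid
Conditions: NaOH, THF/MeOH/H2O, 60 °C; then aq. HCl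
Reagents that add atoms: sodium hydroxide, [Na+].[OH-]
Why: Saponification cleaves only the benzyl ester; the aryl benzyl ether and methyl ethers are inert to hydroxide.

Step 7
Reactants: 8 (2R,3R)-5,7-bis(benzyloxy)-2-[3,4-bis(benzyloxy)phenyl]chroman-3-ol; 11 3-(benzyloxy)-4,5-dimethoxybenzoic acid
Product: 12 (2R,3R)-5,7-bis(benzyloxy)-2-[3,4-bis(benzyloxy)phenyl]chroman-3-yl 3-(benzyloxy)-4,5-dimethoxybenzoate
Conditions: DCC, DMAP, CH2Cl2, 0 °C to rt
Reagents that add atoms: none
Why: Steglich esterification acylates the C3 oxygen without touching the C3–O bond, so both stereocentres are retained; C2 is no longer epimerisable once the carbonyl is gone.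

Step 8
Reactants: 12 (2R,3R)-5,7-bis(benzyloxy)-2-[3,4-bis(benzyloxy)phenyl]chroman-3-yl 3-(benzyloxy)-4,5-dimethoxybenzoate
Product: 13 (2R,3R)-2-(3,4-dihydroxyphenyl)-5,7-dihydroxychroman-3-yl 3-hydroxy-4,5-dimethoxybenzoate (target)
Conditions: H2 (1 atm), 20% Pd(OH)2/C, THF/MeOH, rt
Reagents that add atoms: none
Why: Catalytic hydrogenolysis removes all five aryl benzyl ethers under neutral conditions that should leave the ester, the methyl ethers, the cyclic C2–O1 ether and both stereocentres intact.

**Compound list**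

1 | 3,4-bis(benzyloxy)benzaldehyde | O=Cc1ccc(OCc2ccccc2)c(OCc2ccccc2)c1 | starting material
2 | ethynylmagnesium bromide | C#C[Mg]Br | starting material
3 | rac-1-[3,4-bis(benzyloxy)phenyl]prop-2-yn-1-ol | C#CC(O)c1ccc(OCc2ccccc2)c(OCc2ccccc2)c1 | intermediate
4 | 3,5-bis(benzyloxy)phenol | Oc1cc(OCc2ccccc2)cc(OCc2ccccc2)c1 | starting material
5 | rac-1,2-bis(benzyloxy)-4-{1-[3,5-bis(benzyloxy)phenoxy]prop-2-yn-1-yl}benzene | C#CC(Oc1cc(OCc2ccccc2)cc(OCc2ccccc2)c1)c1ccc(OCc2ccccc2)c(OCc2ccccc2)c1 | intermediate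
6 | α-oxo gold carbene (Me4tBuXPhos)Au=CH–C(=O)–CH(OAr)Ar′, bis(triflyl)imide salt | CC(C)c1cc(C(C)C)c(-c2c(C)c(C)c(C)c(C)c2[P+](C(C)(C)C)(C(C)(C)C)[Au]=CC(=O)C(Oc2cc(OCc3ccccc3)cc(OCc3ccccc3)c2)c2ccc(OCc3ccccc3)c(OCc3ccccc3)c2)c(C(C)C)c1.O=S(=O)([N-]S(=O)(=O)C(F)(F)F)C(F)(F)F | intermediate
7 | rac-5,7-bis(benzyloxy)-2-[3,4-bis(benzyloxy)phenyl]chroman-3-one | O=C1Cc2c(OCc3ccccc3)cc(OCc3ccccc3)cc2OC1c1ccc(OCc2ccccc2)c(OCc2ccccc2)c1 | intermediate
8 | (2R,3R)-5,7-bis(benzyloxy)-2-[3,4-bis(benzyloxy)phenyl]chroman-3-ol | O[C@@H]1Cc2c(OCc3ccccc3)cc(OCc3ccccc3)cc2O[C@@H]1c1ccc(OCc2ccccc2)c(OCc2ccccc2)c1 | intermediate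
9 | 3-hydroxy-4,5-dimethoxybenzoic acid | COc1cc(C(=O)O)cc(O)c1OC | starting material
10 | benzyl 3-(benzyloxy)-4,5-dimethoxybenzoate | COc1cc(C(=O)OCc2ccccc2)cc(OCc2ccccc2)c1OC | intermediate
11 | 3-(benzyloxy)-4,5-dimethoxybenzoic acid | COc1cc(C(=O)O)cc(OCc2ccccc2)c1OC | intermediate
12 | (2R,3R)-5,7-bis(benzyloxy)-2-[3,4-bis(benzyloxy)phenyl]chroman-3-yl 3-(benzyloxy)-4,5-dimethoxybenzoate | COc1cc(C(=O)O[C@@H]2Cc3c(OCc4ccccc4)cc(OCc4ccccc4)cc3O[C@@H]2c2ccc(OCc3ccccc3)c(OCc3ccccc3)c2)cc(OCc2ccccc2)c1OC | intermediate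
13 | (2R,3R)-2-(3,4-dihydroxyphenyl)-5,7-dihydroxychroman-3-yl 3-hydroxy-4,5-dimethoxybenzoate | COc1cc(C(=O)O[C@@H]2Cc3c(O)cc(O)cc3O[C@@H]2c2ccc(O)c(O)c2)cc(O)c1OC | target

**Step count.** Total: 8 steps. Longest linear sequence: 6 steps (steps 1, 2, 3, 4, 7, 8); steps 5 and 6 form the two-step side branch to acid 11.

**Steps most likely to fail**

1. Step 4 (key step). Enolisation towards C2 may be too slow against hydride transfer, so that the mismatched ketone enantiomer is reduced before it racemises and enantiomeric or cis/trans control is lost. The ketone may also degrade oxidatively in the basic medium. Fallback with known chemistry, setting out from 7 and returning at 8: 7 is reduced with L-Selectride in THF at −78 °C, which attacks anti to the C2 aryl group and should give the racemic 2,3-cis alcohol rac-5,7,3′,4′-tetra-O-benzylepicatechin F1. Acylation with (1S)-(−)-camphanic chloride (Et3N, DMAP, CH2Cl2) gives the diastereomeric pair (2R,3R)-camphanate F2 and (2S,3S)-camphanate F3, which are separated by crystallisation or chromatography. Cleavage of F2 with LiOH in aqueous THF/MeOH returns 8.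

2. Step 3. Cationic gold may trigger 6-endo hydroarylation of the alkyne by the electron-rich phloroglucinol ring, or ionisation of the doubly activated benzylic/propargylic C–O bond, faster than oxygen transfer from the N-oxide. Fallback setting out from 5 and returning at 7: the hydroarylation is run on purpose (Ph3PAuNTf2 without oxidant, CH2Cl2, rt, or thermal propargyl Claisen rearrangement in PhNEt2) to give rac-5,7-bis(benzyloxy)-2-[3,4-bis(benzyloxy)phenyl]-2H-chromene F4. Hydroboration–oxidation (BH3·THF, then NaOH/H2O2), with boron adding to C3 anti to the C2 aryl group, should give rac-2,3-trans-5,7,3′,4′-tetra-O-benzylflavan-3-ol F5. Dess–Martin periodinane oxidation of F5 gives 7.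

3. Step 2. The oxyphosphonium ion of the electron-rich benzylic–propargylic alcohol may ionise, diverting the reaction to C-alkylation of the phloroglucinol ring, SN2′ attack or elimination in place of O-alkylation. Fallback setting out from 3 and returning at 5: 3 is acetylated (Ac2O, pyridine, DMAP) to rac-1-[3,4-bis(benzyloxy)phenyl]prop-2-yn-1-yl acetate F6. F6 is coupled with phenol 4 by copper-catalysed propargylic etherification through a copper allenylidene (Cu(I) triflate, pybox ligand, iPr2NEt, −10 °C), which gives 5.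

**Further compounds**

F1 | step 4 | rac-(2R*,3R*)-5,7-bis(benzyloxy)-2-[3,4-bis(benzyloxy)phenyl]chroman-3-ol (racemic cis alcohol, both enantiomers) | O[C@@H]1Cc2c(OCc3ccccc3)cc(OCc3ccccc3)cc2O[C@@H]1c1ccc(OCc2ccccc2)c(OCc2ccccc2)c1.O[C@H]1Cc2c(OCc3ccccc3)cc(OCc3ccccc3)cc2O[C@H]1c1ccc(OCc2ccccc2)c(OCc2ccccc2)c1
F2 | step 4 | (2R,3R)-5,7-bis(benzyloxy)-2-[3,4-bis(benzyloxy)phenyl]chroman-3-yl (1S,4R)-camphanate | O=C(O[C@@H]1Cc2c(OCc3ccccc3)cc(OCc3ccccc3)cc2O[C@@H]1c1ccc(OCc2ccccc2)c(OCc2ccccc2)c1)[C@@]12CC[C@@](C)(C(=O)O1)C2(C)C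
F3 | step 4 | (2S,3S)-5,7-bis(benzyloxy)-2-[3,4-bis(benzyloxy)phenyl]chroman-3-yl (1S,4R)-camphanate | O=C(O[C@H]1Cc2c(OCc3ccccc3)cc(OCc3ccccc3)cc2O[C@H]1c1ccc(OCc2ccccc2)c(OCc2ccccc2)c1)[C@@]12CC[C@@](C)(C(=O)O1)C2(C)C
F4 | step 3 | rac-5,7-bis(benzyloxy)-2-[3,4-bis(benzyloxy)phenyl]-2H-chromene | C1=CC(c2ccc(OCc3ccccc3)c(OCc3ccccc3)c2)Oc2cc(OCc3ccccc3)cc(OCc3ccccc3)c21
F5 | step 3 | rac-(2R*,3S*)-5,7-bis(benzyloxy)-2-[3,4-bis(benzyloxy)phenyl]chroman-3-ol (racemic trans alcohol, both enantiomers) | O[C@H]1Cc2c(OCc3ccccc3)cc(OCc3ccccc3)cc2O[C@@H]1c1ccc(OCc2ccccc2)c(OCc2ccccc2)c1.O[C@@H]1Cc2c(OCc3ccccc3)cc(OCc3ccccc3)cc2O[C@H]1c1ccc(OCc2ccccc2)c(OCc2ccccc2)c1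
F6 | step 2 | rac-1-[3,4-bis(benzyloxy)phenyl]prop-2-yn-1-yl acetate | CC(=O)OC(C#C)c1ccc(OCc2ccccc2)c(OCc2ccccc2)c1
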